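**Ret­rosynthetic overview**
- Licochalcone D ⇐ global MOM removal from the tris-MOM (E)-chalcone.
- Chalcone Cα–Cβ bond ⇐ Claisen–Schmidt aldol condensation of MOM-protected 4-hydroxy-3-prenylacetophenone (ring A) with 2-methoxy-3,4-bis(methoxymethoxy)benzaldehyde (ring B).
- Ring A ketone ⇐ aromatic Claisen rearrangement of the 1,1-dimethylallyl ether ⇐ alkyne semihydrogenation ⇐ 4-hydroxyacetophenone + 3-chloro-3-methylbut-1-yne.
- Ring B aldehyde ⇐ 2-O-methylation ⇐ chelation-controlled 3,4-bis-MOM protection of 2,3,4-trihydroxybenzaldehyde.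
- No ring is formed: both benzene rings are bought intact; the ring A fragment is finished first, the ring B fragment second, then they are joined.

Assumption: licochalcone D has no stereocentre, so "single enantiomer" is read as the single (E)-alkene isomer given in the SMILES.

**Route**

Step 1
Reactants: 1 4-hydroxyacetophenone; 2 3-chloro-3-methylbut-1-yne
Product: 3 1-[4-(2-methylbut-3-yn-2-yloxy)phenyl]ethanone
Conditions: DBU (1.3 equiv), CuCl2·2H2O (0.5 mol %), MeCN, 0 °C to rt, 5 h
Reagents that add atoms: none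
Why: Copper-catalysed propargylic substitution (O-alkylation of the phenol by the tertiary propargylic chloride), for which an acidic para-acyl phenol is a favourable substrate, while DBU at 0 °C does not enolise the ketone.

Step 2
Reactants: 3 1-[4-(2-methylbut-3-yn-2-yloxy)phenyl]ethanone
Product: 4 1-[4-(2-methylbut-3-en-2-yloxy)phenyl]ethanone
Conditions: H2 (1 atm), 5% Pd/CaCO3 poisoned with Pb(OAc)2, quinoline, EtOAc, rt, stopped after 1.0 equiv H2
Reagents that add atoms: none
Why: Lindlar reduction (semihydrogenation of the terminal alkyne to the alkene) on a poisoned catalyst that leaves the aryl ketone and the tertiary ether untouched.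

Step 3
Reactants: 4 1-[4-(2-methylbut-3-en-2-yloxy)phenyl]ethanone
Product: 6 1-[4-hydroxy-3-(3-methylbut-2-enyl)phenyl]ethanone, via ortho-dienone 5 (not isolated)
Conditions: PhNEt2, 190 °C, N2, 2 h
Reagents that add atoms: none
Why: Aromatic Claisen [3,3]-sigmatropic rearrangement in which the terminal CH2 of the 1,1-dimethylallyl group bonds to either of the two equivalent ortho carbons (para is blocked) and the dienone tautomerises to the ortho-prenyl phenol, the basic solvent suppressing acid-catalysed chroman formation; the transient stereocentre of 5 is lost on rearomatisation.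

Step 4
Reactants: 6 1-[4-hydroxy-3-(3-methylbut-2-enyl)phenyl]ethanone
Product: 7 1-[4-(methoxymethoxy)-3-(3-methylbut-2-enyl)phenyl]ethanone
Conditions: MOMCl (1.5 equiv), i-Pr2NEt (2 equiv), CH2Cl2, 0 °C to rt
Reagents that add atoms: chloromethyl methyl ether (MOMCl), COCCl
Why: Williamson-type O-alkylation to the MOM acetal, which removes the phenoxide that would otherwise deactivate the methyl ketone toward enolisation in the aldol step.

Step 5
Reactants: 8 2,3,4-trihydroxybenzaldehyde
Product: 9 2-hydroxy-3,4-bis(methoxymethoxy)benzaldehyde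
Conditions: MOMCl (2.1 equiv), i-Pr2NEt (2.3 equiv), CH2Cl2, 0 °C to rt
Reagents that add atoms: chloromethyl methyl ether (MOMCl), COCCl
Why: Chelation-controlled selective O-alkylation, because the 2-OH is locked in a strong intramolecular hydrogen bond to the aldehyde and stays free while the 4-OH and 3-OH are converted to MOM acetals.

Step 6
Reactants: 9 2-hydroxy-3,4-bis(methoxymethoxy)benzaldehyde
Product: 10 2-methoxy-3,4-bis(methoxymethoxy)benzaldehyde
Conditions: MeI (2 equiv), K2CO3 (2 equiv), DMF, 40 °C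
Reagents that add atoms: iodomethane (MeI), CI
Why: Williamson ether synthesis in a polar aprotic solvent that breaks the chelate and methylates the one remaining phenol, the MOM acetals and the non-enolisable aldehyde being inert to K2CO3.

Step 7
Reactants: 7 1-[4-(methoxymethoxy)-3-(3-methylbut-2-enyl)phenyl]ethanone; 10 2-methoxy-3,4-bis(methoxymethoxy)benzaldehyde
Product: 12 (E)-3-[2-methoxy-3,4-bis(methoxymethoxy)phenyl]-1-[4-(methoxymethoxy)-3-(3-methylbut-2-enyl)phenyl]prop-2-en-1-one, via aldol adduct 11 (not isolated)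
Conditions: KOH (50% aq, 6 equiv), EtOH, rt, 24–36 h
Reagents that add atoms: none
Why: Claisen–Schmidt crossed aldol condensation in which only the ketone can enolise and only the aldehyde is a good acceptor, and the E1cB dehydration of the β-hydroxy ketone gives the thermodynamically favoured (E)-enone with MOM ethers and prenyl group stable to base.

Step 8
Reactants: 12 (E)-3-[2-methoxy-3,4-bis(methoxymethoxy)phenyl]-1-[4-(methoxymethoxy)-3-(3-methylbut-2-enyl)phenyl]prop-2-en-1-one
Product: 13 licochalcone D = (E)-3-(3,4-dihydroxy-2-methoxyphenyl)-1-[4-hydroxy-3-(3-methylbut-2-enyl)phenyl]prop-2-en-1-one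
Conditions: 3 M aq HCl, MeOH, 45 °C, 1–2 h (TLC control)
Reagents that add atoms: none
Why: Acid-catalysed acetal methanolysis removes all three MOM groups under conditions mild enough to spare the prenyl alkene, and with no 2'-OH on ring A the chalcone cannot cyclise to a flavanone, so the (E)-enone is retained.

**Compound list**

1 | 4-hydroxyacetophenone | CC(=O)c1ccc(O)cc1 | starting material
2 | 3-chloro-3-methylbut-1-yne | C#CC(C)(C)Cl | starting material
3 | 1-[4-(2-methylbut-3-yn-2-yloxy)phenyl]ethanone | CC(=O)c1ccc(OC(C)(C)C#C)cc1 | intermediate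
4 | 1-[4-(2-methylbut-3-en-2-yloxy)phenyl]ethanone | CC(=O)c1ccc(OC(C)(C)C=C)cc1 | intermediate
5 | 4-acetyl-6-(3-methylbut-2-enyl)cyclohexa-2,4-dien-1-one (racemic, transient ortho-dienone) | CC(=O)C1=CC(CC=C(C)C)C(=O)C=C1 | intermediate (not isolated)
6 | 1-[4-hydroxy-3-(3-methylbut-2-enyl)phenyl]ethanone (4-hydroxy-3-prenylacetophenone) | CC(=O)c1ccc(O)c(CC=C(C)C)c1 | intermediate
7 | 1-[4-(methoxymethoxy)-3-(3-methylbut-2-enyl)phenyl]ethanone | CC(=O)c1ccc(OCOC)c(CC=C(C)C)c1 | intermediate
8 | 2,3,4-trihydroxybenzaldehyde | O=Cc1ccc(O)c(O)c1O | starting material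
9 | 2-hydroxy-3,4-bis(methoxymethoxy)benzaldehyde | O=Cc1ccc(OCOC)c(OCOC)c1O | intermediate
10 | 2-methoxy-3,4-bis(methoxymethoxy)benzaldehyde | COc1c(C=O)ccc(OCOC)c1OCOC | intermediate
11 | 3-hydroxy-3-[2-methoxy-3,4-bis(methoxymethoxy)phenyl]-1-[4-(methoxymethoxy)-3-(3-methylbut-2-enyl)phenyl]propan-1-one (racemic aldol adduct) | COc1c(C(O)CC(=O)c2ccc(OCOC)c(CC=C(C)C)c2)ccc(OCOC)c1OCOC | intermediate (not isolated)
12 | (E)-3-[2-methoxy-3,4-bis(methoxymethoxy)phenyl]-1-[4-(methoxymethoxy)-3-(3-methylbut-2-enyl)phenyl]prop-2-en-1-one | COc1c(/C=C/C(=O)c2ccc(OCOC)c(CC=C(C)C)c2)ccc(OCOC)c1OCOC | intermediate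
13 | licochalcone D, (E)-3-(3,4-dihydroxy-2-methoxyphenyl)-1-[4-hydroxy-3-(3-methylbut-2-enyl)phenyl]prop-2-en-1-one | COc1c(/C=C/C(=O)c2ccc(O)c(CC=C(C)C)c2)ccc(O)c1O | target

**Totals**
Total step count: 8. Longest linear sequence: 6 steps (steps 1, 2, 3, 4, 7, 8 from 4-hydroxyacetophenone); the aldehyde branch is 2 steps before the convergence.

**Three steps most likely to fail, with fallbacks**

Risk 1, the Claisen rearrangement of step 3. The tertiary allyl ether may fragment to 1 and isoprene, or the product may cyclise to a chroman at 190 °C. The fallback installs the prenyl group by cross-coupling instead; it sets out from 1 and comes back to the route at 7, replacing steps 1–4. Mono-iodination of 1 ortho to the hydroxyl (NIS, cat. p-TsOH, MeCN, rt) gives 1-(4-hydroxy-3-iodophenyl)ethanone F1. MOM protection (MOMCl, i-Pr2NEt, CH2Cl2) gives 1-[3-iodo-4-(methoxymethoxy)phenyl]ethanone F2. Stille coupling of the aryl iodide with tributyl(3-methylbut-2-enyl)stannane (Pd(PPh3)4, a zerovalent palladium catalyst, DMF, 90 °C) joins the aryl group to the less hindered allyl terminus and delivers 7 directly. Any minor reverse-prenyl isomer is removed by chromatography.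

Risk 2, the regioselective bis-MOM protection of step 5. Mixtures of mono-, 2,4-bis- and tris-protected aldehydes are possible. The fallback differentiates the hydroxyls with a cyclic ketal instead; it sets out from 8 and comes back at 10, replacing steps 5–6. Heating 8 with dichlorodiphenylmethane (Ph2CCl2, Ph2O, 170 °C) bridges the non-chelated 3,4-diol and gives 4-hydroxy-2,2-diphenyl-1,3-benzodioxole-5-carbaldehyde F3. Methylation (MeI, K2CO3, DMF) gives 4-methoxy-2,2-diphenyl-1,3-benzodioxole-5-carbaldehyde F4. Ketal hydrolysis (AcOH/H2O 4:1, reflux) gives 3,4-dihydroxy-2-methoxybenzaldehyde F5. Exhaustive MOM protection (MOMCl 3 equiv, i-Pr2NEt, CH2Cl2), which now needs no selectivity, gives 10.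

Risk 3, the acidic global deprotection of step 8. HCl can add the ortho phenol or methanol across the prenyl alkene (chroman or tertiary ether by-products). The fallback replaces MOM by allyl ethers, which are removed without acid; it sets out from 8 and 6 and comes back at 13.
- Aldehyde branch: chelation-controlled bis-allylation of 8 (allyl bromide 2.1 equiv, K2CO3, DMF, rt) gives 2-hydroxy-3,4-bis(prop-2-enyloxy)benzaldehyde F6, and methylation (MeI, K2CO3, DMF) gives 2-methoxy-3,4-bis(prop-2-enyloxy)benzaldehyde F7.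
- Ketone branch: allylation of 6 (allyl bromide, K2CO3, acetone, reflux) gives 1-[3-(3-methylbut-2-enyl)-4-(prop-2-enyloxy)phenyl]ethanone F8.
- Condensation: the same Claisen–Schmidt reaction (KOH, EtOH, rt) passes through 3-hydroxy-3-[2-methoxy-3,4-bis(prop-2-enyloxy)phenyl]-1-[3-(3-methylbut-2-enyl)-4-(prop-2-enyloxy)phenyl]propan-1-one F9, which is not isolated, and gives (E)-3-[2-methoxy-3,4-bis(prop-2-enyloxy)phenyl]-1-[3-(3-methylbut-2-enyl)-4-(prop-2-enyloxy)phenyl]prop-2-en-1-one F10.
- Deallylation: Pd(PPh3)4 (5 mol %), K2CO3, MeOH, rt under argon, then mild acidification on work-up, cleaves the three O-allyl groups through π-allyl palladium intermediates and gives 13. The C-bound prenyl group and the enone are not touched.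

**Further compounds**

F1 | step 3 | 1-(4-hydroxy-3-iodophenyl)ethanone | CC(=O)c1ccc(O)c(I)c1
F2 | step 3 | 1-[3-iodo-4-(methoxymethoxy)phenyl]ethanone | CC(=O)c1ccc(OCOC)c(I)c1
F3 | step 5 | 4-hydroxy-2,2-diphenyl-1,3-benzodioxole-5-carbaldehyde | O=Cc1ccc2OC(c3ccccc3)(c3ccccc3)Oc2c1O
F4 | step 5 | 4-methoxy-2,2-diphenyl-1,3-benzodioxole-5-carbaldehyde | COc1c(C=O)ccc2OC(c3ccccc3)(c3ccccc3)Oc12
F5 | step 5 | 3,4-dihydroxy-2-methoxybenzaldehyde | COc1c(C=O)ccc(O)c1O
F6 | step 8 | 2-hydroxy-3,4-bis(prop-2-enyloxy)benzaldehyde | O=Cc1ccc(OCC=C)c(OCC=C)c1O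
F7 | step 8 | 2-methoxy-3,4-bis(prop-2-enyloxy)benzaldehyde | COc1c(C=O)ccc(OCC=C)c1OCC=C
F8 | step 8 | 1-[3-(3-methylbut-2-enyl)-4-(prop-2-enyloxy)phenyl]ethanone | CC(=O)c1ccc(OCC=C)c(CC=C(C)C)c1
F9 | step 8 | 3-hydroxy-3-[2-methoxy-3,4-bis(prop-2-enyloxy)phenyl]-1-[3-(3-methylbut-2-enyl)-4-(prop-2-enyloxy)phenyl]propan-1-one (racemic, not isolated) | COc1c(C(O)CC(=O)c2ccc(OCC=C)c(CC=C(C)C)c2)ccc(OCC=C)c1OCC=C
F10 | step 8 | (E)-3-[2-methoxy-3,4-bis(prop-2-enyloxy)phenyl]-1-[3-(3-methylbut-2-enyl)-4-(prop-2-enyloxy)phenyl]prop-2-en-1-one | COc1c(/C=C/C(=O)c2ccc(OCC=C)c(CC=C(C)C)c2)ccc(OCC=C)c1OCC=C
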